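Readings and results were computed with made-up constants; scatter was added.

Work in equivalents of coupling partner and in the logarithm of the starting material left, not in hours.

| setting | alder | elm | dusk | noon | winter |
|---|---|---|---|---|---|
| starting material | 21 mM | 21 mM | 21 mM | 21 mM | 21 mM |
| coupling partner | 0.88 equiv | 3.2 equiv | 1.20 equiv | 2.50 equiv | 5.00 equiv |
| free catalyst | 15 mol% | 15 mol% | 15 mol% | 15 mol% | 15 mol% |
| remark | run made earlier | run made earlier |  |  |  |
| time |  |  | 25 h | 25 h | 25 h |

| run | time / h | target / % | starting material / % |
|---|---|---|---|
| alder | 4.00 | 15.7 | 26.0 |
| alder | 8.00 | 20.4 | 19.9 |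
| alder | 10.0 | 21.3 | 18.6 |
| alder | 15.0 | 21.2 | 18.3 |
| alder | 20.0 | 21.6 | 17.9 |
| alder | 25.0 | 22.0 | 18.1 |
| elm | 4.00 | 7.2 | 68.9 |
| elm | 8.00 | 7.7 | 66.7 |
| elm | 10.0 | 7.5 | 67.3 |
| elm | 15.0 | 7.9 | 65.9 |
| elm | 20.0 | 8.3 | 67.8 |
| elm | 25.0 | 8.0 | 67.0 |

(each reading ± 1 percentage point)

- steps that have been proposed: starting material + free catalyst -> free catalyst + intermediate; coupling partner + free catalyst + intermediate -> free catalyst + target; coupling partner + free catalyst -> spent catalyst
- "hardly changes" means that all values lie within two and a half points (for a concentration: within two and a half percent of the largest)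

- amount of target at the end, in percent of the starting material charged for dusk, noon, winter, in this order
- how that number moves from the first to the last of them (rises all the way / falls, then rises / hardly changes / falls all the way / rises, then falls)

Read the ladder from its fastest rung. Elm stops first: its starting material reads 68.9 % at 4.00 h and 67.0 % at 25.0 h. Alder stops later, reading 18.6 % at 10.0 h and 18.1 % at 25.0 h. Coupling trails conversion: the balance of alder's last readings leaves 59.9 % as intermediate, more than the 22.0 % of target. The clock is the slowest rung, since 25 h outlasts both stops, so treat an end reading as a stopped flask and remove time.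

Let x = ln(charged/left) for starting material. The proposed steps give dx/dt = a·c(free catalyst) and −dc(free catalyst)/dt = b·c(coupling partner)·c(free catalyst). Divide them: time and c(free catalyst) cancel, and each unit of x costs free catalyst in proportion to c(coupling partner). At equal loading and concentration, mean equivalents of coupling partner times the final x of a stopped flask is therefore constant.

Take the mean as the charge less half of what target and the off-cycle spent catalyst took, counting the whole 15 mol% loading as spent catalyst. Elm's last readings give x = 0.400 and mean 3.08 equivalents, so the conversion budget, mean equivalents times final x, reads 1.24. Alder, reckoned the same way, reads 1.19.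

My own reckoning sets target aside in the mean. It gives x of 1.10, 0.509 and 0.251 for dusk, noon and winter. Divide coupling by conversion as well, taking intermediate as 1 − e^(−x), a rough step that counts target as intermediate, and target becomes r·(mean equivalents)·(x − 1 + e^(−x)). Elm reads r = 0.368. So I expect 17.9 %, 9.84 % and 5.25 %, falling throughout.

The forecast says 17.5 %, 9.8 % and 5.2 %, falls all the way, below mine at dusk: “Target falls steadily, because extra partner costs more conversion than it gains in coupling.”

The flasks give 17.4 %, 9.55 % and 5.10 %: falls all the way.

    starting material + free catalyst → free catalyst + intermediate (k = 226 M⁻¹ h⁻¹)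
    coupling partner + free catalyst + intermediate → free catalyst + target (k = 4740 M⁻² h⁻¹)
    coupling partner + free catalyst → spent catalyst (k = 27.9 M⁻¹ h⁻¹)

Dusk ends with 51.1 % as intermediate beside that target. Spend the budget of 1.24 on winter: 96 % of its coupling partner is left, so the mean is 4.90 equivalents, and 78.1 % of starting material is left, so x = 0.247. Winter's product is 1.21.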